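Atom labels used throughout: benzofuran numbering O1, C2, C3, C3a, C4–C7, C7a. Primes mark the aryl ring on C2, double primes mark the prenyl group. Cα and Cβ are the enone carbons of chalcone 11.

## Analysis of the target

Ebenfuran IV (19) is a fully aromatic 2-arylbenzofuran. C2 carries a 4-hydroxy-2-methoxyphenyl ring, C3 a formyl group, C4 a hydroxyl group, C5 a prenyl group and C6 a methoxy group; only C7 carries hydrogen. The molecule has no stereocentre, and the prenyl double bond ends in two methyl groups, so it is achiral and every difficulty is regiochemical. Five neighbouring positions (C2–C6) are substituted, and the C3 formyl group is wedged between the ortho-substituted C2 aryl ring and C4–OH, to which it is hydrogen-bonded. The benzo ring is of the phloroglucinol type: C5 and C7 are each activated by three oxygens, so electrophilic formylation (C3 against C5/C7) and electrophilic prenylation (C5 against C7) cannot be trusted. Two phenols and two methyl ethers must be told apart. The trisubstituted alkene next to a free phenol is sensitive to acid (chroman formation) and to electrophilic oxidants.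

The first feature the route uses is the chain C2–C3–CHO, with an aryl carbon on C2 (C1') and an aryl carbon on C3 (C3a). This is the 1,2-diaryl-C3 unit of an isoflavonoid, that is, of a chalcone after a 1,2-aryl shift. The second feature is that C3a is flanked by two oxygen-bearing carbons, C7a (O1) and C4 (OH). Without the O1–C2 bond and the prenyl group, the benzo ring is therefore a symmetric 2,6-dioxygenated 4-methoxyphenyl group, and C5 is the only free ortho position of C4–OH.

## Retrosynthetic reasoning

**O4'–Si.** 19 comes from its 4'-O-silyl ether 18. O4' is the more acidic, unchelated phenol and would react first in any O-alkylation, so it must be masked while C4–OH is used. A bulky silyl group is chosen because it outlasts the sulfonic acid of the key step and leaves under fluoride, which harms neither the prenyl group nor the aldehyde.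

**C5–C1''.** The prenyl bond of 18 is cut back to the C4–O bond of the tertiary allyl ether 17. This ether comes from the propargyl ether 16, made from phenol 14 and the C5 halide 15. A [3,3] shift from O4 can only end at C5, because the other ortho carbon, C3a, is quaternary, so the C5/C7 problem disappears. The prenyl group is placed after the oxidation because a trisubstituted alkene would not survive an electrophilic iodine(III) reagent.

**O1–C2 and C3–C3a (key disconnection).** In 14 the furan ring is opened at O1–C2, and C3a is moved back from C3 to the formyl carbon. This leads through the cyclic acetal 13 and the keto acetal 12 to the open-chain chalcone 11. In 11 the future formyl carbon is Cβ, C3 is Cα and C2 is the ketone carbon. The forward reaction must oxidise the alkene, shift the trioxygenated aryl group from Cβ to Cα, unmask the two ortho oxygens, close one of them on the ketone and release the aldehyde. The cut is made here because it copies the aryl shift of the isoflavonoid pathway. It also delivers the C3 carbon substituent as part of the skeleton rather than by substitution on a crowded heteroarene. Its precursor has a symmetric migrating ring, so the choice of ring-closing oxygen needs no control, and the oxygen left over is exactly the C4–OH handle needed for the prenyl transfer.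

**Cα=Cβ.** 11 is cut at the alkene into methyl ketone 7 and aldehyde 5, joined through enolate 8, aldolate 9 and mesylate 10. This one bond joins the two halves and is the most convergent point of the route.

**The two arenes.** Aldehyde 5 comes from the symmetric bis-acetal 2 by metalation between the two directing groups (through 3 and 4), and 2 comes from commercial 1. Ketone 7 is the silyl ether of commercial 6, which already holds the O2' methyl ether. That methyl ether also blocks any closure to a chromone in the key step.

## Alternatives that were turned down

**Alternative 1:** the textbook route cuts C2–C1' or the alkyne bond, and later C3–CHO. Sonogashira coupling of iodophenol A1 with arylacetylene A2 and 5-endo-dig closure would give the 3-unsubstituted 2-arylbenzofuran A3, followed by Vilsmeier–Haack formylation and then prenylation.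
- The formyl carbon must enter A3 by electrophilic substitution, where C3 competes with C7 and C5, each activated by three oxygens. C3 is also the most hindered of the three, lying between the ortho-substituted aryl ring and the C4 oxygen substituent.
- A1 needs monoprotection of a symmetric diol and iodination between two oxygens, and A2 needs its own homologation.
- C2, C3 and C5 are each served by a separate operation, so no step does more than one job and the sequence is longer.

**Alternative 2:** oxidative ring contraction of a flavylium salt. Acid condensation of dihydroxyaldehyde A4 with 6 would give flavylium chloride A5 without protecting groups. Aqueous peroxide would add to C2 of the pyrylium ring, a Baeyer–Villiger-type C2–C3 cleavage would give ester aldehyde A6, and attack of its methylene carbon on the ester carbonyl would close the furan.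
- It is very short, but the reaction type is sound only when the pyrylium C3 bears a substituent.
- In A6 an arylacetaldehyde sits next to a free ortho hydroxyl group. That group would add to the aldehyde and dehydrate faster than carbon can attack a donor-deactivated aroyl ester.
- Free electron-rich phenols and the product aldehyde (Dakin-type cleavage) would face peroxide.
- Both phenols would emerge free, so an extra protection step returns, and the risk is spread over several events.

**Alternative 3:** build the benzo ring last by a Danheiser benzannulation. This combines furyl diazoketone A7 with ynol ether A8 through Wolff rearrangement, [2+2] cycloaddition, 4π opening and 6π closure onto the furan C3. It would place C4–OH, C5-prenyl, C6–OMe and C7–H regiospecifically and give acetal A9.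
- The mapping is perfect, but A7 is a 2,4,5-trisubstituted furan that already holds the aryl ring and the masked formyl group, and it needs a regiocontrolled synthesis of its own.
- A8 is a non-commercial, acid-labile skipped enyne ether.
- The 6π closure must occur next to the bulky acetal. The precursor costs more than the key step gains.

Key step: step 5

Assumption: the SMILES holds no stereocentre and no E/Z element, so the target is achiral, and "single enantiomer" is read as the single constitution shown.

## Route

Step 1
Reactants: 1 5-methoxybenzene-1,3-diol
Product: 2 1-methoxy-3,5-bis(methoxymethoxy)benzene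
Conditions: MOMCl, i-Pr2NEt, CH2Cl2, 0 °C → rt
Reagents that add atoms: chloromethyl methyl ether, COCCl
Why: Twofold O-alkylation of the phenols with a hard, very reactive electrophile. The MOM groups direct the metalation of step 2, shield the ring oxygens from the oxidant in step 5 and leave under the acid of that same step.

Step 2
Reactants: 2 1-methoxy-3,5-bis(methoxymethoxy)benzene
Product: 5 4-methoxy-2,6-bis(methoxymethoxy)benzaldehyde, via aryllithium 3 (not isolated), via lithium hemiaminalate 4 (not isolated)
Conditions: n-BuLi, TMEDA, THF, 0 °C; DMF, 0 °C → rt; H2O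
Reagents that add atoms: N,N-dimethylformamide, CN(C)C=O; n-butyllithium, [Li]CCCC (lithium in 3 and 4 only)
Why: Directed ortho-metalation; the carbon between the two chelating MOM ethers is better coordinated and more acidic than the carbons between OMOM and OMe. Formylation of an aryllithium with DMF is standard, and this carbon becomes the C3 formyl carbon of the target.

Step 3
Reactants: 6 1-(4-hydroxy-2-methoxyphenyl)ethan-1-one
Product: 7 1-{2-methoxy-4-[(triisopropylsilyl)oxy]phenyl}ethan-1-one
Conditions: TIPSCl, imidazole, DMF, rt
Reagents that add atoms: triisopropylsilyl chloride, CC(C)[Si](Cl)(C(C)C)C(C)C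
Why: Standard silylation of an acidic, unhindered phenol. The aryl TIPS ether resists sulfonic acid, iodine(III) and heat, and is removed by fluoride at the end.

Step 4
Reactants: 7 1-{2-methoxy-4-[(triisopropylsilyl)oxy]phenyl}ethan-1-one; 5 4-methoxy-2,6-bis(methoxymethoxy)benzaldehyde
Product: 11 (E)-3-[4-methoxy-2,6-bis(methoxymethoxy)phenyl]-1-{2-methoxy-4-[(triisopropylsilyl)oxy]phenyl}prop-2-en-1-one, via lithium enolate 8 (not isolated), via lithium aldolate 9 (not isolated), via benzylic mesylate 10 (not isolated)
Conditions: LiHMDS, THF, −78 °C; 5, −78 → −20 °C; MsCl, Et3N, −20 °C → rt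
Reagents that add atoms: lithium hexamethyldisilazide, [Li]N([Si](C)(C)C)[Si](C)(C)C (lithium in 8 and 9 only); methanesulfonyl chloride, CS(=O)(=O)Cl (mesyl group in 10 only)
Why: Directed aldol addition of a preformed lithium enolate, then mesylation and elimination. The amide base spares the aryl silyl ether that hydroxide would cleave, and trapping of 9 forestalls retro-aldol. The very electron-rich benzylic mesylate eliminates readily to the less strained E alkene.

Step 5
Reactants: 11 (E)-3-[4-methoxy-2,6-bis(methoxymethoxy)phenyl]-1-{2-methoxy-4-[(triisopropylsilyl)oxy]phenyl}prop-2-en-1-one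
Product: 14 4-hydroxy-6-methoxy-2-{2-methoxy-4-[(triisopropylsilyl)oxy]phenyl}benzofuran-3-carbaldehyde, via keto acetal 12 (not isolated), via cyclic acetal 13 (not isolated)
Conditions: PhI(OH)OTs (1.05 equiv), MeOH, 0 °C → rt; then 40 °C; evaporate; (CF3)2CHOH, H2O (5 equiv), rt → 40 °C
Reagents that add atoms: methanol, CO (methoxy groups of 12 and 13 only); water, O (formyl oxygen of 14)
Why: The iodane, tempered by methanol, adds to Cα of the push-pull alkene of 11 while methanol caps Cβ, whose cation is stabilised by the three ring oxygens; loss of iodobenzene from Cα is assisted by the trioxygenated aryl group through a phenonium ion, so the aryl carbon moves from Cβ to Cα (new C3–C3a bond) and Cβ is trapped as the dimethyl acetal of 12. The closest known reaction type is the iodine(III)- or thallium(III)-mediated oxidative 1,2-aryl migration of chalcones to 1,2-diaryl-3,3-dimethoxypropan-1-ones, the laboratory copy of the aryl shift of isoflavonoid biosynthesis, and the second half follows the known acid-induced conversion of rearranged 2-(methoxymethoxy)chalcones into 3-formylbenzofurans in a fluorinated alcohol. The sulfonic acid released by the oxidant methanolyses both MOM groups, and one phenol closes 5-exo-trig on the acetal-derived oxocarbenium ion to the resting state 13. In hexafluoroisopropanol, which ionises well but is too weakly basic to remove H3, 13 reopens instead of losing methanol, the phenol adds 5-exo-trig to the protonated ketone (O1–C2 bond), water leaves through a cation stabilised by the 2-methoxy-4-silyloxyphenyl group so that the furan ring becomes aromatic, and added water converts the remaining oxocarbenium ion into the C3 formyl group. No stereocentre is set, since the centres of 12 and 13 are racemic, need no control and are erased on aromatisation. Migration selectivity rests on the far higher migratory aptitude of the 2,4,6-trioxygenated aryl group over hydrogen or aroyl, and alkene-over-arene selectivity rests on the conjugation of all three donors to Cα, on a single equivalent of oxidant and on keeping the fluorinated alcohol out of the oxidation stage. The site of ring closure needs no control because the two ortho oxygens of the migrated ring are constitutionally equivalent and either gives 14, and closure to a chromone is impossible because O2' is a methyl ether. The TIPS ether is the one protecting group stable to the sulfonic acid, so 14 emerges with only C4–OH free.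

Step 6
Reactants: 14 4-hydroxy-6-methoxy-2-{2-methoxy-4-[(triisopropylsilyl)oxy]phenyl}benzofuran-3-carbaldehyde; 15 3-chloro-3-methylbut-1-yne
Product: 16 6-methoxy-4-[(2-methylbut-3-yn-2-yl)oxy]-2-{2-methoxy-4-[(triisopropylsilyl)oxy]phenyl}benzofuran-3-carbaldehyde
Conditions: DBU, CuCl2·2H2O (1 mol %), MeCN, 0 °C
Reagents that add atoms: none
Why: Copper-catalysed propargylic etherification of a phenol with a tertiary propargylic halide, a reaction that works best with acidic phenols such as the carbonyl-conjugated C4–OH. DBU breaks the hydrogen bond to the formyl group, and O4' is blocked, so only O4 can react.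

Step 7
Reactants: 16 6-methoxy-4-[(2-methylbut-3-yn-2-yl)oxy]-2-{2-methoxy-4-[(triisopropylsilyl)oxy]phenyl}benzofuran-3-carbaldehyde
Product: 18 4-hydroxy-6-methoxy-5-(3-methylbut-2-en-1-yl)-2-{2-methoxy-4-[(triisopropylsilyl)oxy]phenyl}benzofuran-3-carbaldehyde, via tert-allyl ether 17 (not isolated)
Conditions: H2 (1 atm), Lindlar catalyst, quinoline, toluene, rt; filter; 110 °C
Reagents that add atoms: none
Why: Semi-hydrogenation over poisoned palladium stops at the alkene, and the aromatic Claisen rearrangement of the 1,1-dimethylallyl ether transposes the allyl unit, so a linear prenyl group lands on the ortho carbon. C3a is quaternary, so only attack at C5 can rearomatise by tautomerisation. The geminal methyl groups and the regained hydrogen bond to the formyl group lower the barrier.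

Step 8
Reactants: 18 4-hydroxy-6-methoxy-5-(3-methylbut-2-en-1-yl)-2-{2-methoxy-4-[(triisopropylsilyl)oxy]phenyl}benzofuran-3-carbaldehyde
Product: 19 Ebenfuran IV, 4-hydroxy-2-(4-hydroxy-2-methoxyphenyl)-6-methoxy-5-(3-methylbut-2-en-1-yl)benzofuran-3-carbaldehyde
Conditions: TBAF, AcOH, THF, 0 °C
Reagents that add atoms: none
Why: Fluoride-induced cleavage of an aryl silyl ether, fast here because the phenoxide is a vinylogous carboxylate. The acetic acid buffer keeps the medium neutral, so neither the aldehyde nor the ortho-prenylphenol is touched.

## Compound list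

1 | 5-methoxybenzene-1,3-diol | COc1cc(O)cc(O)c1 | starting material
2 | 1-methoxy-3,5-bis(methoxymethoxy)benzene | COCOc1cc(OC)cc(OCOC)c1 | intermediate
3 | [4-methoxy-2,6-bis(methoxymethoxy)phenyl]lithium | [Li]c1c(OCOC)cc(OC)cc1OCOC | intermediate
4 | lithium (dimethylamino)[4-methoxy-2,6-bis(methoxymethoxy)phenyl]methanolate | [Li]OC(N(C)C)c1c(OCOC)cc(OC)cc1OCOC | intermediate
5 | 4-methoxy-2,6-bis(methoxymethoxy)benzaldehyde | COCOc1cc(OC)cc(OCOC)c1C=O | intermediate
6 | 1-(4-hydroxy-2-methoxyphenyl)ethan-1-one | CC(=O)c1ccc(O)cc1OC | starting material
7 | 1-{2-methoxy-4-[(triisopropylsilyl)oxy]phenyl}ethan-1-one | CC(=O)c1ccc(O[Si](C(C)C)(C(C)C)C(C)C)cc1OC | intermediate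
8 | lithium enolate of 7 | [Li]OC(=C)c1ccc(O[Si](C(C)C)(C(C)C)C(C)C)cc1OC | intermediate
9 | lithium aldolate from 8 and 5 (racemic) | [Li]OC(CC(=O)c1ccc(O[Si](C(C)C)(C(C)C)C(C)C)cc1OC)c1c(OCOC)cc(OC)cc1OCOC | intermediate
10 | β-(methanesulfonyloxy) ketone from 9 (racemic) | CS(=O)(=O)OC(CC(=O)c1ccc(O[Si](C(C)C)(C(C)C)C(C)C)cc1OC)c1c(OCOC)cc(OC)cc1OCOC | intermediate
11 | (E)-3-[4-methoxy-2,6-bis(methoxymethoxy)phenyl]-1-{2-methoxy-4-[(triisopropylsilyl)oxy]phenyl}prop-2-en-1-one | COCOc1cc(OC)cc(OCOC)c1/C=C/C(=O)c1ccc(O[Si](C(C)C)(C(C)C)C(C)C)cc1OC | intermediate
12 | 3,3-dimethoxy-2-[4-methoxy-2,6-bis(methoxymethoxy)phenyl]-1-{2-methoxy-4-[(triisopropylsilyl)oxy]phenyl}propan-1-one (racemic) | COCOc1cc(OC)cc(OCOC)c1C(C(OC)OC)C(=O)c1ccc(O[Si](C(C)C)(C(C)C)C(C)C)cc1OC | intermediate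
13 | (4-hydroxy-2,6-dimethoxy-2,3-dihydrobenzofuran-3-yl){2-methoxy-4-[(triisopropylsilyl)oxy]phenyl}methanone (racemic, mixture of diastereomers) | COC1Oc2cc(OC)cc(O)c2C1C(=O)c1ccc(O[Si](C(C)C)(C(C)C)C(C)C)cc1OC | intermediate
14 | 4-hydroxy-6-methoxy-2-{2-methoxy-4-[(triisopropylsilyl)oxy]phenyl}benzofuran-3-carbaldehyde | COc1cc(O[Si](C(C)C)(C(C)C)C(C)C)ccc1-c1oc2cc(OC)cc(O)c2c1C=O | intermediate
15 | 3-chloro-3-methylbut-1-yne | C#CC(C)(C)Cl | starting material
16 | 6-methoxy-4-[(2-methylbut-3-yn-2-yl)oxy]-2-{2-methoxy-4-[(triisopropylsilyl)oxy]phenyl}benzofuran-3-carbaldehyde | C#CC(C)(C)Oc1cc(OC)cc2oc(-c3ccc(O[Si](C(C)C)(C(C)C)C(C)C)cc3OC)c(C=O)c12 | intermediate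
17 | 6-methoxy-4-[(2-methylbut-3-en-2-yl)oxy]-2-{2-methoxy-4-[(triisopropylsilyl)oxy]phenyl}benzofuran-3-carbaldehyde | C=CC(C)(C)Oc1cc(OC)cc2oc(-c3ccc(O[Si](C(C)C)(C(C)C)C(C)C)cc3OC)c(C=O)c12 | intermediate
18 | 4-hydroxy-6-methoxy-5-(3-methylbut-2-en-1-yl)-2-{2-methoxy-4-[(triisopropylsilyl)oxy]phenyl}benzofuran-3-carbaldehyde | COc1cc(O[Si](C(C)C)(C(C)C)C(C)C)ccc1-c1oc2cc(OC)c(CC=C(C)C)c(O)c2c1C=O | intermediate
19 | Ebenfuran IV | COc1cc(O)ccc1-c1oc2cc(OC)c(CC=C(C)C)c(O)c2c1C=O | target

## Step count and risk

Total step count: 8. Longest linear sequence: 7 steps (steps 1, 2, 4, 5, 6, 7 and 8, from 1 to 19). Step 3 lies on the short branch.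

**Step 5 (key step).** Three processes are most likely to go wrong.
- The iodane may attack the free ring positions of the trioxygenated arene instead of Cα. Those positions are also activated by three oxygens.
- The MOM groups may fall off before the oxidation is complete, which would expose a phenol to iodine(III).
- In the second half, the cyclic acetal may aromatise by loss of methanol before it can reopen, which would leave the aroyl group on C3.

The fallback sets out from 11 and comes back at 14, and it replaces the electrophilic oxidant by a nucleophilic one. Epoxidation of the enone with t-BuOOH and DBU in toluene cannot touch the arenes and should give the racemic trans-epoxide F1. BF3·OEt2 at low temperature opens F1 at the benzylic carbon, and a Meinwald-type rearrangement with 1,2-aroyl shift gives the β-keto aldehyde F2, which has the same 1,2-diaryl connectivity as 12. Sulfonic acid in methanol and then in hexafluoroisopropanol removes the MOM groups and closes F2 to 14.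

**Step 6.** The C4 oxygen is hydrogen-bonded to the formyl group and crowded by it, so etherification with a tertiary electrophile may be slow. During a long exposure to DBU the silyl group may wander between phenoxides. The fallback sets out from 14 and comes back at 18, bypassing steps 6 and 7. O-alkylation with the primary halide prenyl bromide (K2CO3, acetone) should give the O-prenyl ether F3. Montmorillonite K10 in CH2Cl2 then induces a [1,3] shift through a tight ion pair to the neighbouring C5.

**Step 7.** Hydrogenation may run on past the alkene. On heating, the tertiary allyl ether of a good phenoxide leaving group may fragment by loss of the C5 unit as a diene instead of rearranging. The fallback sets out from 14 and comes back at 18, and it avoids a tertiary ether altogether. Allyl bromide and K2CO3 give the allyl ether F4. A thermal Claisen rearrangement (N,N-diethylaniline, 190 °C) gives the 5-allylphenol F5 with the same ortho specificity. Cross metathesis with 2-methylbut-2-ene over a second-generation ruthenium alkylidene converts the allyl group into the prenyl group.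

**Step 4.** Addition of the enolate to a hindered, electron-rich aldehyde may be reversible, so retro-aldol may outrun mesylation, and conversion may stall. The fallback sets out from 6, uses 5, and comes back at 14, at the price of one more step. 6 is protected with MOMCl and i-Pr2NEt as the MOM ether F6. A hydroxide-mediated Claisen–Schmidt condensation with 5 (KOH, EtOH–H2O, rt) gives the tris-MOM chalcone F7 under thermodynamic control. The conditions of step 5 convert F7 into the diphenol F8. One equivalent of TIPSCl with imidazole then silylates only the unchelated, more acidic O4'–H.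

## Further compounds

F1 | step 5 | trans-{3-[4-methoxy-2,6-bis(methoxymethoxy)phenyl]oxiran-2-yl}{2-methoxy-4-[(triisopropylsilyl)oxy]phenyl}methanone (racemic, relative configuration drawn) | COCOc1cc(OC)cc(OCOC)c1[C@@H]1O[C@H]1C(=O)c1ccc(O[Si](C(C)C)(C(C)C)C(C)C)cc1OC
F2 | step 5 | 2-[4-methoxy-2,6-bis(methoxymethoxy)phenyl]-3-{2-methoxy-4-[(triisopropylsilyl)oxy]phenyl}-3-oxopropanal (racemic, enolisable) | COCOc1cc(OC)cc(OCOC)c1C(C=O)C(=O)c1ccc(O[Si](C(C)C)(C(C)C)C(C)C)cc1OC
F3 | step 6 | 6-methoxy-4-[(3-methylbut-2-en-1-yl)oxy]-2-{2-methoxy-4-[(triisopropylsilyl)oxy]phenyl}benzofuran-3-carbaldehyde | CC(C)=CCOc1cc(OC)cc2oc(-c3ccc(O[Si](C(C)C)(C(C)C)C(C)C)cc3OC)c(C=O)c12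
F4 | step 7 | 4-(allyloxy)-6-methoxy-2-{2-methoxy-4-[(triisopropylsilyl)oxy]phenyl}benzofuran-3-carbaldehyde | C=CCOc1cc(OC)cc2oc(-c3ccc(O[Si](C(C)C)(C(C)C)C(C)C)cc3OC)c(C=O)c12
F5 | step 7 | 5-allyl-4-hydroxy-6-methoxy-2-{2-methoxy-4-[(triisopropylsilyl)oxy]phenyl}benzofuran-3-carbaldehyde | C=CCc1c(OC)cc2oc(-c3ccc(O[Si](C(C)C)(C(C)C)C(C)C)cc3OC)c(C=O)c2c1O
F6 | step 4 | 1-[2-methoxy-4-(methoxymethoxy)phenyl]ethan-1-one | CC(=O)c1ccc(OCOC)cc1OC
F7 | step 4 | (E)-3-[4-methoxy-2,6-bis(methoxymethoxy)phenyl]-1-[2-methoxy-4-(methoxymethoxy)phenyl]prop-2-en-1-one | COCOc1cc(OC)cc(OCOC)c1/C=C/C(=O)c1ccc(OCOC)cc1OC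
F8 | step 4 | 4-hydroxy-2-(4-hydroxy-2-methoxyphenyl)-6-methoxybenzofuran-3-carbaldehyde | COc1cc(O)ccc1-c1oc2cc(OC)cc(O)c2c1C=O
A1 | alternative 1 | 2-iodo-5-methoxy-3-(methoxymethoxy)phenol | COCOc1cc(OC)cc(O)c1I
A2 | alternative 1 | (4-ethynyl-3-methoxyphenoxy)triisopropylsilane | C#Cc1ccc(O[Si](C(C)C)(C(C)C)C(C)C)cc1OC
A3 | alternative 1 | 6-methoxy-4-(methoxymethoxy)-2-{2-methoxy-4-[(triisopropylsilyl)oxy]phenyl}benzofuran | COCOc1cc(OC)cc2oc(-c3ccc(O[Si](C(C)C)(C(C)C)C(C)C)cc3OC)cc12
A4 | alternative 2 | 2,6-dihydroxy-4-methoxybenzaldehyde | COc1cc(O)c(C=O)c(O)c1
A5 | alternative 2 | 5-hydroxy-2-(4-hydroxy-2-methoxyphenyl)-7-methoxychromenylium chloride | COc1cc(O)c2ccc(-c3ccc(O)cc3OC)[o+]c2c1.[Cl-]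
A6 | alternative 2 | 3-hydroxy-5-methoxy-2-(2-oxoethyl)phenyl 4-hydroxy-2-methoxybenzoate | O=CCc1c(O)cc(OC)cc1OC(=O)c1ccc(O)cc1OC
A7 | alternative 3 | 2-diazo-1-[4-(dimethoxymethyl)-5-{2-methoxy-4-[(triisopropylsilyl)oxy]phenyl}furan-2-yl]ethan-1-one | [N-]=[N+]=CC(=O)c1cc(C(OC)OC)c(-c2ccc(O[Si](C(C)C)(C(C)C)C(C)C)cc2OC)o1
A8 | alternative 3 | 1-methoxy-5-methylhex-4-en-1-yne | COC#CCC=C(C)C
A9 | alternative 3 | 3-(dimethoxymethyl)-6-methoxy-5-(3-methylbut-2-en-1-yl)-2-{2-methoxy-4-[(triisopropylsilyl)oxy]phenyl}benzofuran-4-ol | COc1cc(O[Si](C(C)C)(C(C)C)C(C)C)ccc1-c1oc2cc(OC)c(CC=C(C)C)c(O)c2c1C(OC)OC
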